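## Analysis of the target

Compound 21 is a flavone: a benzo-fused 4-pyranone (rings A and C) with a guaiacyl ring B at C2. It is achiral, with no stereocentre and no alkene geometry to set, so every stereocentre in the route is transient and may stay racemic. Ring A is a 1,2,3,5-tetraoxygenated benzene with four different oxygen functions: the ring oxygen O1 at C8a, a methoxy group at C8, a prenyl ether at C7 and a free, carbonyl-chelated phenol at C5. Ring C carries a 3-methoxy group, and ring B a 3'-methoxy group beside a free 4'-phenol. The allylic aryl ether is the sensitive group. It is cleaved by strong or Lewis acids, reduced under hydrogenolysis and rearranges on strong heating, so benzyl ethers and late demethylations are excluded. The main difficulty is placing the ring A oxygens unambiguously (8-methoxy versus the 6-methoxy isomer) and holding 5-OH and 4'-OH masked while 3-OH is methylated. The strategy rests on the C3–C4 bond. It joins the carbonyl carbon C4 to the oxygen-bearing C3, which is the pattern of an acyloin, so ring C can be read as the enol of a 2-arylchromane-3,4-dione whose C3 and C4 both derive from aldehydes.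

## Retrosynthetic reasoning

**21 to 20 (two O–Si bonds).** Both phenols are unveiled last by fluoride. Silyl ethers are chosen because their removal is orthogonal to the prenyl ether, the methyl ethers and the pyranone.

**20 to 19 (O–CH3 at C3).** With 5-O and 4'-O silylated, the enolic 3-OH of flavonol 19 is the only hydroxyl left, so the methylation needs no selectivity.

**19 to 17 (oxidation level at C4).** Flavonol 19 is the enol of dione 18, and 18 is the oxidation product of acyloin 17. The oxidation erases the stereocentres at C2 and C4, so 17 can be a mixture of racemic diastereomers.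

**17 to 16 (C3–C4 bond, the key disconnection).** This is the only C–C bond of ring C that links two oxygenated carbons. Cutting it gives dialdehyde 16, in which both carbons sit at the same oxidation level and are already tied together through the O1–C2 ether. Forward, one aldehyde must become an acyl-anion equivalent and add to the other, which carbene catalysis achieves. C3 thereby receives its oxygen without a separate hydroxylation.

**16 to 15 to 14 (redox adjustment).** No hydride reduces an ester in the presence of an aryl aldehyde. Ester aldehyde 14 is therefore reduced to diol 15 and both alcohols are re-oxidised together.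

**14 to 9 and 13 (O1–C2 ether bond).** This cut divides the molecule into a ring A salicylaldehyde 9 and a ring B α-bromo ester 13. The forward reaction is a phenoxide SN2 displacement at an activated benzylic carbon, and 9 has only one free phenol.

**13 to 11 to 10 (C–Br and O–Si).** The bromide comes from the ester enolate of 11, and 11 from commercial ester 10 by silylation.

**9 to 7 and 8 (O–prenyl bond).** In dihydroxy aldehyde 7 the 4-OH is para to the formyl group and not chelated, while the 2-OH is hydrogen-bonded and flanked. Alkylation with 8 should therefore occur at O4 and leave the 2-OH for the ether bond above.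

**7 to 6 to 5 to 4 (protecting-group exchange and the formyl carbon).** The aldehyde carbon, the future C4, is introduced ortho to the free phenol of symmetric 4, so only one regioisomer is possible. That phenol becomes the 5-oxygen and is silylated (6) before the two acetal groups are removed (7).

**4 to 2 to 1 (C5–O bond).** The fourth oxygen must enter meta to both existing phenol oxygens, where electrophilic substitution cannot reach. Sterically controlled C–H borylation of bis-acetal 2 via boronate 3, followed by oxidation, places it at the only unhindered ring C–H of commercial 1.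

## Alternatives that were turned down

**Alternative 1: ring A by cycloaddition–aromatisation on a pyranone.**
- Disconnection: C8–C8a and C4a–C5, a [4+2] retron.
- Forward key step: the electron-rich diene 1,4-dimethoxy-1,3-bis(trimethylsilyloxy)buta-1,3-diene A2 adds across the C5=C6 bond of the sulfinyl pyranone A1. Elimination of the sulfinyl group and of one methoxy group, with desilylation, aromatises ring A to the 5,7-dihydroxy flavone A3.
- For: no tetraoxygenated benzene has to be made, ring B and the 3-methoxy group are already in place, and only a 7-O-prenylation (the 5-OH is chelated) and a desilylation remain.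
- Against: the dienophile bond of A1 is part of a delocalised vinylogous ester and is activated only by the sulfinyl group. A1 itself needs a multi-step pyranone synthesis with sulfenylation and oxidation at C5. A2 is a hydrolytically fragile tetra-heteroatom diene. The orientation rests on a polarity argument, and a reversed orientation would give the 6-methoxy isomer, which is hard to distinguish from A3.
- Comparison: Alternative 1 is clearly stronger in step economy for ring A. The chosen route offers in its place an oxygen pattern fixed atom by atom through symmetry and chelation, and a precursor built only from classical reactions.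

**Alternative 2: three-component carbonylative assembly of ring C.**
- Disconnection: C4a–C4 and C4–C3, with the carbonyl carbon coming from the gas phase, plus O1–C2.
- Forward key step: carbonylative palladium catalysis joins bromophenol A4 to the enolate of α-methoxy ketone A5, and acid then condenses the phenol onto the aryl ketone to give the tribenzyl flavone A6.
- For: it is the most convergent plan, A5 is simple, and ring C and the 3-methoxy group arise in one operation.
- Against: A4 contains the same tetraoxygenated pattern as salicylaldehyde 9 and adds a regiospecific bromination, so ring A is no cheaper. The C–Br bond is electron-rich and flanked on both sides, which slows oxidative addition to zerovalent palladium. The free phenol and O-acylation or CO-free arylation of the hindered enolate can divert the acyl-palladium species. After debenzylation of A6 the 7-OH and 4'-OH have similar acidity, so the prenyl group cannot be placed selectively without a new protecting-group scheme.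
- Comparison: Alternative 2 is stronger in convergence. The chosen strategy offers in its place a prenyl ether installed early under chelation control and an unambiguous endgame.

**Alternative 3: ring A by electrocyclic ring expansion of a cyclobutenone.**
- Disconnection: C4a–C5, with ring A traced back to a four-membered ring attached to the pyranone.
- Forward key step: heating cyclobutenone A7 opens it to a dienylketene whose ketene carbon closes onto the pyranone C–H carbon. Tautomerisation gives A8, the 4'-O-silyl ether of the target, with the C5 phenol free.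
- For: A8 is one desilylation from the target, all ring A substituents are placed by the four-membered ring, and the conditions are neutral.
- Against: A7 needs a differentiated four-membered-ring building block and a pyranone metallated next to its ring oxygen, where conjugate addition and ring opening compete. In A7 the prenyl group is an allyl vinyl ether, which invites a [3,3] shift at the temperature of ring opening.
- Comparison: Alternative 3 is stronger on the endgame and in elegance. The chosen strategy offers in its place commodity starting materials and no thermal stress on the prenyl ether.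

Key step: step 12

Assumption: ethyl homovanillate (10) is taken as a purchasable ester, and every intermediate with a stereocentre at the future C2 is racemic, which has no consequence for the achiral target.

## Route

Step 1
Reactants: 1 2-methoxyresorcinol (2-methoxybenzene-1,3-diol)
Product: 2 2-methoxy-1,3-bis(methoxymethoxy)benzene
Conditions: NaH, MOMCl, THF/DMF, 0 °C to rt
Reagents that add atoms: chloromethyl methyl ether, COCCl
Why: Double Williamson etherification of the two phenoxides; the small acetal ethers are inert to the iridium catalyst, do not shield C5, and come off later under mild acid that an aryl silyl ether tolerates.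

Step 2
Reactants: 2 2-methoxy-1,3-bis(methoxymethoxy)benzene
Product: 4 4-methoxy-3,5-bis(methoxymethoxy)phenol, via aryl pinacol boronate 3 (not isolated)
Conditions: [Ir(OMe)(cod)]2 (1.5 mol %), 4,4'-di-tert-butyl-2,2'-bipyridine (3 mol %), B2pin2, THF, 80 °C; then KHSO5, acetone/H2O, 0 °C to rt
Reagents that add atoms: bis(pinacolato)diboron, CC1(C)OB(B2OC(C)(C)C(C)(C)O2)OC1(C)C (boryl group of 3); potassium peroxymonosulfate, [K+].[O-]S(=O)(=O)OO (oxygen of 4)
Why: Iridium-catalysed aromatic C–H borylation is sterically governed and C5 is the only ring C–H without an ortho substituent, so boron should enter there alone; peroxide oxidation then replaces boron by oxygen at the same carbon (one-pot borylation/oxidation to a meta-substituted phenol).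

Step 3
Reactants: 4 4-methoxy-3,5-bis(methoxymethoxy)phenol
Product: 5 6-hydroxy-3-methoxy-2,4-bis(methoxymethoxy)benzaldehyde
Conditions: MgCl2, Et3N, (CH2O)n, MeCN, reflux
Reagents that add atoms: formaldehyde (as paraformaldehyde), C=O
Why: Magnesium-phenoxide-mediated ortho-formylation (hydroxymethylation inside the magnesium chelate, then hydride transfer to a second formaldehyde) acts only next to the free OH; the two ortho positions of 4 are equivalent by symmetry, so one salicylaldehyde should form, and its chelated, deactivated ring resists a second formylation.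

Step 4
Reactants: 5 6-hydroxy-3-methoxy-2,4-bis(methoxymethoxy)benzaldehyde
Product: 6 3-methoxy-2,4-bis(methoxymethoxy)-6-(triisopropylsilyloxy)benzaldehyde
Conditions: TIPSCl, imidazole, DMAP (cat.), DMF, rt to 40 °C
Reagents that add atoms: chlorotriisopropylsilane, CC(C)[Si](Cl)(C(C)C)C(C)C
Why: Imidazole-promoted silylation of the chelated phenol; the bulky silyl ether masks the future 5-OH until the last step and withstands carbonate, hydride and hypervalent iodine, and the non-Lewis-acidic conditions leave the two acetals alone.

Step 5
Reactants: 6 3-methoxy-2,4-bis(methoxymethoxy)-6-(triisopropylsilyloxy)benzaldehyde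
Product: 7 2,4-dihydroxy-3-methoxy-6-(triisopropylsilyloxy)benzaldehyde
Conditions: HCl (2 M aq.), MeOH/THF, 40 °C
Reagents that add atoms: none
Why: Acid-catalysed acetal exchange with methanol removes both methoxymethyl groups, whereas aryl triisopropylsilyl ethers cleave only slowly under acid, so the 2-OH and 4-OH are freed selectively.

Step 6
Reactants: 7 2,4-dihydroxy-3-methoxy-6-(triisopropylsilyloxy)benzaldehyde; 8 prenyl bromide (1-bromo-3-methylbut-2-ene)
Product: 9 2-hydroxy-3-methoxy-4-(3-methylbut-2-enyloxy)-6-(triisopropylsilyloxy)benzaldehyde
Conditions: K2CO3 (1.1 equiv), acetone, rt to 40 °C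
Reagents that add atoms: none
Why: Williamson etherification with regiocontrol by acidity and hydrogen bonding: the 4-OH is para to the formyl group and not chelated, so one equivalent of weak base deprotonates it, while the 2-OH is locked in a hydrogen bond to the aldehyde and flanked on both sides; SN2 at the primary allylic bromide gives the O-prenyl ether.

Step 7
Reactants: 10 ethyl homovanillate (ethyl 2-(4-hydroxy-3-methoxyphenyl)acetate)
Product: 11 ethyl 2-[3-methoxy-4-(triisopropylsilyloxy)phenyl]acetate
Conditions: TIPSCl, imidazole, DMF, rt
Reagents that add atoms: chlorotriisopropylsilane, CC(C)[Si](Cl)(C(C)C)C(C)C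
Why: Standard silylation of the guaiacol-type phenol; it masks the future 4'-OH against the alkylations of steps 9 and 14 and is removed together with the 5-O-silyl group at the end.

Step 8
Reactants: 11 ethyl 2-[3-methoxy-4-(triisopropylsilyloxy)phenyl]acetate
Product: 13 ethyl 2-bromo-2-[3-methoxy-4-(triisopropylsilyloxy)phenyl]acetate (racemic), via trimethylsilyl ketene acetal 12 (not isolated)
Conditions: LiN(SiMe3)2, Me3SiCl, THF, −78 °C; then NBS, −78 to 0 °C
Reagents that add atoms: chlorotrimethylsilane, C[Si](C)(C)Cl (silyl group of 12); N-bromosuccinimide, O=C1CCC(=O)N1Br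
Why: The lithium ester enolate is trapped as ketene acetal 12, which is brominated at carbon far faster than the electron-rich ring (enolate α-halogenation), avoiding the nuclear bromination a radical benzylic bromination would risk; the new stereocentre is racemic and is erased later.

Step 9
Reactants: 9 2-hydroxy-3-methoxy-4-(3-methylbut-2-enyloxy)-6-(triisopropylsilyloxy)benzaldehyde; 13 ethyl 2-bromo-2-[3-methoxy-4-(triisopropylsilyloxy)phenyl]acetate
Product: 14 ethyl 2-[2-formyl-6-methoxy-5-(3-methylbut-2-enyloxy)-3-(triisopropylsilyloxy)phenoxy]-2-[3-methoxy-4-(triisopropylsilyloxy)phenyl]acetate (racemic)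
Conditions: K2CO3, MeCN, 40 °C
Reagents that add atoms: none
Why: Williamson ether synthesis forming the O1–C2 bond: the only free phenol of 9 displaces bromide from the doubly activated benzylic α-bromo ester by SN2; hindered 2,6-disubstituted phenoxides are known to alkylate with α-bromo arylacetates, and the stereocentre formed is racemic and later destroyed.

Step 10
Reactants: 14 ethyl 2-[2-formyl-6-methoxy-5-(3-methylbut-2-enyloxy)-3-(triisopropylsilyloxy)phenoxy]-2-[3-methoxy-4-(triisopropylsilyloxy)phenyl]acetate
Product: 15 2-[2-(hydroxymethyl)-6-methoxy-5-(3-methylbut-2-enyloxy)-3-(triisopropylsilyloxy)phenoxy]-2-[3-methoxy-4-(triisopropylsilyloxy)phenyl]ethanol (racemic)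
Conditions: LiAlH4, THF, −20 to 0 °C; non-acidic aqueous work-up
Reagents that add atoms: none
Why: Hydride reduction takes ester and aldehyde to the diol in one operation, since no hydride reduces the ester alone beside an aryl aldehyde; the aryl silyl ethers and the isolated alkene are inert at low temperature.

Step 11
Reactants: 15 2-[2-(hydroxymethyl)-6-methoxy-5-(3-methylbut-2-enyloxy)-3-(triisopropylsilyloxy)phenoxy]-2-[3-methoxy-4-(triisopropylsilyloxy)phenyl]ethanol
Product: 16 3-methoxy-2-[1-(3-methoxy-4-triisopropylsilyloxyphenyl)-2-oxoethoxy]-4-(3-methylbut-2-enyloxy)-6-(triisopropylsilyloxy)benzaldehyde (racemic)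
Conditions: Dess–Martin periodinane (2.4 equiv), pyridine, CH2Cl2, 0 °C to rt
Reagents that add atoms: none
Why: Dess–Martin oxidation of both primary alcohols stops at the aldehyde stage; pyridine buffering protects the acid-labile, electron-rich benzylic alcohol and the enolisable α-aryloxy aldehyde, and 16 is taken on at once without chromatography.

Step 12
Reactants: 16 3-methoxy-2-[1-(3-methoxy-4-triisopropylsilyloxyphenyl)-2-oxoethoxy]-4-(3-methylbut-2-enyloxy)-6-(triisopropylsilyloxy)benzaldehyde
Product: 17 4-hydroxy-8-methoxy-2-[3-methoxy-4-(triisopropylsilyloxy)phenyl]-7-(3-methylbut-2-enyloxy)-5-(triisopropylsilyloxy)chroman-3-one (racemic, mixture of C2/C4 diastereomers)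
Conditions: 3-benzyl-5-(2-hydroxyethyl)-4-methylthiazolium chloride (20 mol %), Et3N (30 mol %), degassed THF (0.02 M), 40 °C, Ar
Reagents that add atoms: none
Why: Et3N deprotonates the thiazolium salt to the thiazol-2-ylidene, which adds reversibly to the more electrophilic side-chain aldehyde, and proton transfer gives the enaminol (Breslow intermediate), an acyl-anion equivalent at the future C3. Its nucleophilic carbon adds to the A-ring formyl carbon (future C4), and collapse of the adduct releases the carbene and leaves the C3 ketone beside the C4 carbinol. The closest known reaction type is the carbene-catalysed intramolecular crossed benzoin cyclisation of salicylaldehyde-derived oxo ethers and of dialdehydes to cyclic acyloins. Ring C closes in the 6-exo-trig mode. The new stereocentre at C4 is set, as far as it is set at all, by the existing C2 centre through a half-chair transition state with the C2 aryl group pseudo-equatorial, and no control is needed because C2 and C4 both become sp2 in step 13. The step needs the right donor and acceptor roles, which the substrate secures because the aryl aldehyde, flanked by two ortho oxygens, cannot reach the planar enaminol and so acts only as acceptor, and either assignment of roles would in any case give the same C3–C4 bond at the same oxidation level. It needs intramolecular to beat intermolecular benzoin, which high dilution and the six-membered transition state favour. It also needs ring closure to outrun expulsion of the A-ring aryloxide from C2 of the enaminol, which is favoured by the acceptor being held five atoms away and by a weak amine base in an aprotic solvent that keep the enaminol neutral.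

Step 13
Reactants: 17 4-hydroxy-8-methoxy-2-[3-methoxy-4-(triisopropylsilyloxy)phenyl]-7-(3-methylbut-2-enyloxy)-5-(triisopropylsilyloxy)chroman-3-one
Product: 19 3-hydroxy-8-methoxy-2-[3-methoxy-4-(triisopropylsilyloxy)phenyl]-7-(3-methylbut-2-enyloxy)-5-(triisopropylsilyloxy)chromen-4-one, via chromane-3,4-dione 18 (not isolated)
Conditions: Cu(OAc)2 (2.2 equiv), pyridine, MeOH, 40 °C, Ar; aq. citric acid work-up
Reagents that add atoms: none
Why: Divalent copper oxidises α-hydroxy ketones to 1,2-diketones through the copper enediolate; dione 18 has an acidic C2–H between O1, the aryl ring and the C3 carbonyl and should tautomerise at once to the conjugated 3-hydroxy-4-pyranone. Exclusion of air and an acidic work-up guard against oxygenative cleavage of the copper flavonolate.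

Step 14
Reactants: 19 3-hydroxy-8-methoxy-2-[3-methoxy-4-(triisopropylsilyloxy)phenyl]-7-(3-methylbut-2-enyloxy)-5-(triisopropylsilyloxy)chromen-4-one
Product: 20 3,8-dimethoxy-2-[3-methoxy-4-(triisopropylsilyloxy)phenyl]-7-(3-methylbut-2-enyloxy)-5-(triisopropylsilyloxy)chromen-4-one
Conditions: MeI, K2CO3, acetone, 40 °C
Reagents that add atoms: iodomethane, CI
Why: Williamson methylation of the only free hydroxyl, the acidic enolic 3-OH; suspended carbonate in acetone is mild enough to leave both aryl silyl ethers, so neither 4'-O nor 5-O can be methylated.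

Step 15
Reactants: 20 3,8-dimethoxy-2-[3-methoxy-4-(triisopropylsilyloxy)phenyl]-7-(3-methylbut-2-enyloxy)-5-(triisopropylsilyloxy)chromen-4-one
Product: 21 5-hydroxy-2-(4-hydroxy-3-methoxyphenyl)-3,8-dimethoxy-7-(3-methylbut-2-enyloxy)chromen-4-one (5,4'-dihydroxy-3,8,3'-trimethoxy-7-prenyloxyflavone)
Conditions: tetrabutylammonium fluoride, AcOH, THF, 0 °C to rt
Reagents that add atoms: none
Why: Fluoride-driven desilylation cleaves both aryl Si–O bonds, and acetic acid keeps the medium near neutral; the methyl ethers, the allylic ether and the pyranone are inert to fluoride.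

## Compound list

1 | 2-methoxyresorcinol | COc1c(O)cccc1O | starting material
2 | 2-methoxy-1,3-bis(methoxymethoxy)benzene | COCOc1cccc(OCOC)c1OC | intermediate
3 | 2-[4-methoxy-3,5-bis(methoxymethoxy)phenyl]-4,4,5,5-tetramethyl-1,3,2-dioxaborolane | COCOc1cc(B2OC(C)(C)C(C)(C)O2)cc(OCOC)c1OC | intermediate (not isolated)
4 | 4-methoxy-3,5-bis(methoxymethoxy)phenol | COCOc1cc(O)cc(OCOC)c1OC | intermediate
5 | 6-hydroxy-3-methoxy-2,4-bis(methoxymethoxy)benzaldehyde | O=Cc1c(O)cc(OCOC)c(OC)c1OCOC | intermediate
6 | 3-methoxy-2,4-bis(methoxymethoxy)-6-(triisopropylsilyloxy)benzaldehyde | O=Cc1c(O[Si](C(C)C)(C(C)C)C(C)C)cc(OCOC)c(OC)c1OCOC | intermediate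
7 | 2,4-dihydroxy-3-methoxy-6-(triisopropylsilyloxy)benzaldehyde | O=Cc1c(O[Si](C(C)C)(C(C)C)C(C)C)cc(O)c(OC)c1O | intermediate
8 | prenyl bromide (1-bromo-3-methylbut-2-ene) | CC(C)=CCBr | starting material
9 | 2-hydroxy-3-methoxy-4-(3-methylbut-2-enyloxy)-6-(triisopropylsilyloxy)benzaldehyde | O=Cc1c(O[Si](C(C)C)(C(C)C)C(C)C)cc(OCC=C(C)C)c(OC)c1O | intermediate
10 | ethyl homovanillate | CCOC(=O)Cc1ccc(O)c(OC)c1 | starting material
11 | ethyl 2-[3-methoxy-4-(triisopropylsilyloxy)phenyl]acetate | CCOC(=O)Cc1ccc(O[Si](C(C)C)(C(C)C)C(C)C)c(OC)c1 | intermediate
12 | 1-ethoxy-2-[3-methoxy-4-(triisopropylsilyloxy)phenyl]-1-(trimethylsilyloxy)ethene | CCOC(O[Si](C)(C)C)=Cc1ccc(O[Si](C(C)C)(C(C)C)C(C)C)c(OC)c1 | intermediate (not isolated)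
13 | ethyl 2-bromo-2-[3-methoxy-4-(triisopropylsilyloxy)phenyl]acetate (racemic) | CCOC(=O)C(Br)c1ccc(O[Si](C(C)C)(C(C)C)C(C)C)c(OC)c1 | intermediate
14 | ethyl 2-[2-formyl-6-methoxy-5-(3-methylbut-2-enyloxy)-3-(triisopropylsilyloxy)phenoxy]-2-[3-methoxy-4-(triisopropylsilyloxy)phenyl]acetate (racemic) | CCOC(=O)C(Oc1c(OC)c(OCC=C(C)C)cc(O[Si](C(C)C)(C(C)C)C(C)C)c1C=O)c1ccc(O[Si](C(C)C)(C(C)C)C(C)C)c(OC)c1 | intermediate
15 | 2-[2-(hydroxymethyl)-6-methoxy-5-(3-methylbut-2-enyloxy)-3-(triisopropylsilyloxy)phenoxy]-2-[3-methoxy-4-(triisopropylsilyloxy)phenyl]ethanol (racemic) | OCC(Oc1c(OC)c(OCC=C(C)C)cc(O[Si](C(C)C)(C(C)C)C(C)C)c1CO)c1ccc(O[Si](C(C)C)(C(C)C)C(C)C)c(OC)c1 | intermediate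
16 | 3-methoxy-2-[1-(3-methoxy-4-triisopropylsilyloxyphenyl)-2-oxoethoxy]-4-(3-methylbut-2-enyloxy)-6-(triisopropylsilyloxy)benzaldehyde (racemic) | COc1c(OCC=C(C)C)cc(O[Si](C(C)C)(C(C)C)C(C)C)c(C=O)c1OC(C=O)c1ccc(O[Si](C(C)C)(C(C)C)C(C)C)c(OC)c1 | intermediate
17 | 4-hydroxy-8-methoxy-2-[3-methoxy-4-(triisopropylsilyloxy)phenyl]-7-(3-methylbut-2-enyloxy)-5-(triisopropylsilyloxy)chroman-3-one (racemic, mixture of diastereomers) | COc1c(OCC=C(C)C)cc(O[Si](C(C)C)(C(C)C)C(C)C)c2c1OC(c1ccc(O[Si](C(C)C)(C(C)C)C(C)C)c(OC)c1)C(=O)C2O | intermediate
18 | 8-methoxy-2-[3-methoxy-4-(triisopropylsilyloxy)phenyl]-7-(3-methylbut-2-enyloxy)-5-(triisopropylsilyloxy)chromane-3,4-dione (racemic) | COc1c(OCC=C(C)C)cc(O[Si](C(C)C)(C(C)C)C(C)C)c2c1OC(c1ccc(O[Si](C(C)C)(C(C)C)C(C)C)c(OC)c1)C(=O)C2=O | intermediate (not isolated)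
19 | 3-hydroxy-8-methoxy-2-[3-methoxy-4-(triisopropylsilyloxy)phenyl]-7-(3-methylbut-2-enyloxy)-5-(triisopropylsilyloxy)chromen-4-one | COc1cc(-c2oc3c(OC)c(OCC=C(C)C)cc(O[Si](C(C)C)(C(C)C)C(C)C)c3c(=O)c2O)ccc1O[Si](C(C)C)(C(C)C)C(C)C | intermediate
20 | 3,8-dimethoxy-2-[3-methoxy-4-(triisopropylsilyloxy)phenyl]-7-(3-methylbut-2-enyloxy)-5-(triisopropylsilyloxy)chromen-4-one | COc1cc(-c2oc3c(OC)c(OCC=C(C)C)cc(O[Si](C(C)C)(C(C)C)C(C)C)c3c(=O)c2OC)ccc1O[Si](C(C)C)(C(C)C)C(C)C | intermediate
21 | 5,4'-dihydroxy-3,8,3'-trimethoxy-7-prenyloxyflavone | COc1cc(-c2oc3c(OC)c(OCC=C(C)C)cc(O)c3c(=O)c2OC)ccc1O | target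

## Step count and least certain steps

Total: 15 steps. Longest linear sequence: 13 steps (steps 1–6 and 9–15); the ring B branch (steps 7 and 8) joins at step 9.

**Step 12 (key step).**
- What may go wrong: the enaminol may expel the A-ring aryloxide from C2 (an E1cB-type internal redox ending in acyl transfer) instead of adding to the aryl aldehyde. The aryloxide is a fair leaving group because of its ortho-formyl substituent, while the acceptor aldehyde is electron-rich and flanked by an ortho silyloxy group. Base-induced enolisation and aldol self-condensation of the sensitive side-chain aldehyde would also drain material.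
- Fallback, by known chemistry, from 9 to 20, bypassing steps 9–14: methoxymethylmagnesium chloride (excess) adds to the aldehyde of 9 to give the 2-methoxy-1-arylethanol F1. MnO2 oxidises its benzylic carbinol to the ω-methoxyacetophenone F2. The dianion of F2 (LiN(SiMe3)2, THF, −78 °C) is C-aroylated with 3-methoxy-4-(triisopropylsilyloxy)benzoyl chloride F3, made from commercial vanillic acid by silylation and oxalyl chloride, in a Baker–Venkataraman-type acylation that gives the 2-methoxy-1,3-diketone F4. Warming F4 in acetic acid closes ring C by attack of the phenol on the B-ring ketone and loss of water, giving 20.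

**Step 9.**
- What may go wrong: slow displacement, because the phenoxide is hydrogen-bonded and flanked on both sides. This leaves time for solvolysis of the labile benzylic bromide and for carbonate-induced desilylation.
- Fallback from 11 and 9 to 14: hydroxylate the enolate of 11 with 2-(phenylsulfonyl)-3-phenyloxaziridine to the mandelate-type α-hydroxy ester F5, then couple F5 with the acidic phenol 9 under Mitsunobu conditions (PPh3, diisopropyl azodicarboxylate, THF) to give 14.

**Step 11.**
- What may go wrong: acid-induced ionisation of the trioxygenated benzylic alcohol during the oxidation, with capture of the cation by the neighbouring primary alcohol, and enolisation, hydration or air oxidation of the α-aryloxy aldehyde on handling.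
- Fallback from 15 to 16 in two chemoselective stages under neutral to basic conditions: MnO2 in CH2Cl2 oxidises only the benzylic alcohol to give the hydroxy aldehyde F6. A Parikh–Doering oxidation (SO3·pyridine, DMSO, i-Pr2NEt) of the remaining primary alcohol then gives 16, which is used at once.

**Step 6.**
- What may go wrong: over-alkylation at the chelated 2-OH, C-prenylation of the electron-rich ring, or loss of the silyl group under carbonate.
- Fallback from 7 to 9: Mitsunobu etherification with 3-methylbut-2-en-1-ol (PPh3, diisopropyl azodicarboxylate, THF, 0 °C). It alkylates the more acidic, non-chelated 4-OH without any base and makes no new intermediate.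

## Further compounds

F1 | step 12 | 1-[2-hydroxy-3-methoxy-4-(3-methylbut-2-enyloxy)-6-(triisopropylsilyloxy)phenyl]-2-methoxyethanol (racemic) | COCC(O)c1c(O)c(OC)c(OCC=C(C)C)cc1O[Si](C(C)C)(C(C)C)C(C)C
F2 | step 12 | 1-[2-hydroxy-3-methoxy-4-(3-methylbut-2-enyloxy)-6-(triisopropylsilyloxy)phenyl]-2-methoxyethanone | COCC(=O)c1c(O)c(OC)c(OCC=C(C)C)cc1O[Si](C(C)C)(C(C)C)C(C)C
F3 | step 12 | 3-methoxy-4-(triisopropylsilyloxy)benzoyl chloride | COc1cc(C(=O)Cl)ccc1O[Si](C(C)C)(C(C)C)C(C)C
F4 | step 12 | 1-[2-hydroxy-3-methoxy-4-(3-methylbut-2-enyloxy)-6-(triisopropylsilyloxy)phenyl]-2-methoxy-3-[3-methoxy-4-(triisopropylsilyloxy)phenyl]propane-1,3-dione (racemic) | COC(C(=O)c1ccc(O[Si](C(C)C)(C(C)C)C(C)C)c(OC)c1)C(=O)c1c(O)c(OC)c(OCC=C(C)C)cc1O[Si](C(C)C)(C(C)C)C(C)C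
F5 | step 9 | ethyl 2-hydroxy-2-[3-methoxy-4-(triisopropylsilyloxy)phenyl]acetate (racemic) | CCOC(=O)C(O)c1ccc(O[Si](C(C)C)(C(C)C)C(C)C)c(OC)c1
F6 | step 11 | 2-[2-hydroxy-1-(3-methoxy-4-triisopropylsilyloxyphenyl)ethoxy]-3-methoxy-4-(3-methylbut-2-enyloxy)-6-(triisopropylsilyloxy)benzaldehyde (racemic) | OCC(Oc1c(OC)c(OCC=C(C)C)cc(O[Si](C(C)C)(C(C)C)C(C)C)c1C=O)c1ccc(O[Si](C(C)C)(C(C)C)C(C)C)c(OC)c1
F0 | step 6 | none | none
A1 | alternative 1 | 3-methoxy-2-[3-methoxy-4-(triisopropylsilyloxy)phenyl]-5-(phenylsulfinyl)pyran-4-one | COc1cc(-c2occ(S(=O)c3ccccc3)c(=O)c2OC)ccc1O[Si](C(C)C)(C(C)C)C(C)C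
A2 | alternative 1 | 1,4-dimethoxy-1,3-bis(trimethylsilyloxy)buta-1,3-diene | COC=C(O[Si](C)(C)C)C=C(OC)O[Si](C)(C)C
A3 | alternative 1 | 5,7-dihydroxy-3,8-dimethoxy-2-(3-methoxy-4-triisopropylsilyloxyphenyl)chromen-4-one | COc1cc(-c2oc3c(OC)c(O)cc(O)c3c(=O)c2OC)ccc1O[Si](C(C)C)(C(C)C)C(C)C
A4 | alternative 2 | 3,5-bis(benzyloxy)-2-bromo-6-methoxyphenol | COc1c(O)c(Br)c(OCc2ccccc2)cc1OCc1ccccc1
A5 | alternative 2 | 1-(4-benzyloxy-3-methoxyphenyl)-2-methoxyethanone | COCC(=O)c1ccc(OCc2ccccc2)c(OC)c1
A6 | alternative 2 | 5,7-bis(benzyloxy)-2-(4-benzyloxy-3-methoxyphenyl)-3,8-dimethoxychromen-4-one | COc1cc(-c2oc3c(OC)c(OCc4ccccc4)cc(OCc4ccccc4)c3c(=O)c2OC)ccc1OCc1ccccc1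
A7 | alternative 3 | 4-methoxy-4-[5-methoxy-6-(3-methoxy-4-tert-butyldimethylsilyloxyphenyl)-4-oxopyran-2-yl]-3-(3-methylbut-2-enyloxy)cyclobut-2-en-1-one (racemic) | COC1(c2cc(=O)c(OC)c(-c3ccc(O[Si](C)(C)C(C)(C)C)c(OC)c3)o2)C(=O)C=C1OCC=C(C)C
A8 | alternative 3 | 4'-O-tert-butyldimethylsilyl ether of the target | COc1cc(-c2oc3c(OC)c(OCC=C(C)C)cc(O)c3c(=O)c2OC)ccc1O[Si](C)(C)C(C)(C)C
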